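**Assumption:** benzyloxyacetaldehyde, (R)-β-citronellene, (R)-4-benzyl-1,3-oxazolidin-2-one and angelic acid are bought as such; minor diastereomers are removed by chromatography where a step is not fully selective.

## Retrosynthetic overview

1. Target ⇐ acetonide hydrolysis and (Z)-angeloylation of the free secondary hydroxyl of a saturated cyclodecane acetonide diol.
2. Cyclodecane ⇐ diimide reduction of a cyclodecene from ring-closing metathesis of an acyclic diene. The dioxolane (acetonide) ring is formed first, on the aldehyde fragment; the ten-membered carbocycle is formed second and last.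
3. Hydroxyisopropyl group ⇐ methyl ester + MeMgBr; ester ⇐ Evans syn-aldol adduct.
4. Key C–C bond (CH–O carbon to the CH that carries the hydroxyisopropyl group) ⇐ intermolecular boron aldol of a (5R)-5-methylhept-6-enoyl oxazolidinone with a cis-5-allyl-1,3-dioxolane-4-carbaldehyde.
5. Aldehyde ⇐ Sharpless kinetic-resolution epoxidation of a racemic isopropenyl carbinol, then vinyl-Grignard epoxide opening; imide ⇐ (R)-β-citronellene (C-methyl stereocentre) by oxidative cleavage and one-carbon homologation.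

## Forward route

**Step 1**
Reactants: 1 benzyloxyacetaldehyde
Product: 2 rac-1-(benzyloxy)-3-methylbut-3-en-2-ol
Conditions: CH2=C(CH3)MgBr, THF, −78 → 0 °C; aq. NH4Cl
Reagents that add atoms: isopropenylmagnesium bromide, CC(=C)[Mg]Br
Why: Grignard 1,2-addition to an unhindered aldehyde gives the racemic secondary allylic alcohol that the next step resolves, so no stereocontrol is needed here.

**Step 2**
Reactants: 2 rac-1-(benzyloxy)-3-methylbut-3-en-2-ol
Product: 3 (1S)-2-(benzyloxy)-1-[(2R)-2-methyloxiran-2-yl]ethan-1-ol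
Conditions: Ti(OiPr)4 (10 mol %), L-(+)-DIPT (15 mol %), TBHP (0.5 equiv), 4 Å MS, CH2Cl2, −20 °C
Reagents that add atoms: tert-butyl hydroperoxide, CC(C)(C)OO
Why: Sharpless kinetic resolution by asymmetric epoxidation: with L-(+)-tartrate only the (R)-alcohol is epoxidised fast, on the alkene face away from its CH2OBn group, which sets the quaternary epoxide carbon as R and erythro to the carbinol centre, while the (S)-alcohol stays behind and is separated (maximum yield 50 %).

**Step 3**
Reactants: 3 (1S)-2-(benzyloxy)-1-[(2R)-2-methyloxiran-2-yl]ethan-1-ol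
Product: 4 (2S,3R)-1-(benzyloxy)-3-methylhex-5-ene-2,3-diol
Conditions: CH2=CHMgBr (3 equiv), CuI (10 mol %), THF, −30 → 0 °C
Reagents that add atoms: vinylmagnesium bromide, C=C[Mg]Br
Why: copper-catalysed SN2 opening of the epoxide at its unhindered CH2 terminus installs the allyl group and leaves both C–O stereocentres untouched, giving the anti tertiary/secondary diol.

**Step 4**
Reactants: 4 (2S,3R)-1-(benzyloxy)-3-methylhex-5-ene-2,3-diol
Product: 5 (4S,5R)-4-[(benzyloxy)methyl]-2,2,5-trimethyl-5-(prop-2-en-1-yl)-1,3-dioxolane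
Conditions: 2,2-dimethoxypropane, PPTS (cat.), CH2Cl2, rt
Reagents that add atoms: 2,2-dimethoxypropane, COC(C)(C)OC
Why: acid-catalysed transketalisation closes the five-membered acetonide on the 1,2-diol without touching a stereocentre and places the allyl and CH2OBn arms cis on the ring.

**Step 5**
Reactants: 5 (4S,5R)-4-[(benzyloxy)methyl]-2,2,5-trimethyl-5-(prop-2-en-1-yl)-1,3-dioxolane
Product: 6 [(4S,5R)-2,2,5-trimethyl-5-(prop-2-en-1-yl)-1,3-dioxolan-4-yl]methanol
Conditions: Na, NH3(l), THF, −78 °C; NH4Cl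
Reagents that add atoms: none
Why: dissolving-metal (Birch-type) debenzylation cleaves the benzylic C–O bond while the isolated terminal alkene and the acetonide are inert, which avoids hydrogenolysis conditions.

**Step 6**
Reactants: 6 [(4S,5R)-2,2,5-trimethyl-5-(prop-2-en-1-yl)-1,3-dioxolan-4-yl]methanol
Product: 7 (4R,5R)-2,2,5-trimethyl-5-(prop-2-en-1-yl)-1,3-dioxolane-4-carbaldehyde
Conditions: Dess–Martin periodinane, NaHCO3, CH2Cl2, 0 °C → rt
Reagents that add atoms: none
Why: buffered Dess–Martin oxidation gives the α-alkoxy aldehyde under non-basic conditions that do not epimerise the α-stereocentre (the crude aldehyde is used at once).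

**Step 7**
Reactants: 8 (3R)-3,7-dimethylocta-1,6-diene ((R)-β-citronellene)
Product: 10 (4R)-4-methylhex-5-enal, via epoxide 9 (not isolated)
Conditions: mCPBA (1.0 equiv), CH2Cl2, 0 °C; then H5IO6, THF/H2O, 0 °C → rt
Reagents that add atoms: 3-chloroperoxybenzoic acid, O=C(OO)c1cccc(Cl)c1
Why: Prilezhaev epoxidation selects the electron-rich trisubstituted alkene over the vinyl group and periodic acid then hydrolyses and cleaves the epoxide (glycol cleavage), the methyl stereocentre coming unchanged from the chiral pool.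

**Step 8**
Reactants: 10 (4R)-4-methylhex-5-enal
Product: 12 (5R)-5-methylhept-6-enal, via enol ether 11 (not isolated)
Conditions: Ph3P(CH2OMe)Cl, KN(SiMe3)2, THF, 0 °C → rt; then 2 M HCl, THF, rt
Reagents that add atoms: (methoxymethyl)triphenylphosphonium chloride, COC[P+](c1ccccc1)(c1ccccc1)c1ccccc1.[Cl-]; water, O
Why: Wittig methoxymethylenation followed by acid hydrolysis of the enol ether is a standard one-carbon aldehyde homologation, and the remote stereocentre cannot epimerise.

**Step 9**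
Reactants: 12 (5R)-5-methylhept-6-enal
Product: 13 (5R)-5-methylhept-6-enoic acid
Conditions: NaClO2, NaH2PO4, 2-methylbut-2-ene, t-BuOH/H2O, rt
Reagents that add atoms: sodium chlorite, [Na+].[O-]Cl=O
Why: Pinnick oxidation converts the aldehyde to the acid chemoselectively, the alkene scavenger protecting the vinyl group from hypochlorous acid.

**Step 10**
Reactants: 13 (5R)-5-methylhept-6-enoic acid; 14 (4R)-4-benzyl-1,3-oxazolidin-2-one
Product: 16 (4R)-4-benzyl-3-[(5R)-5-methylhept-6-enoyl]-1,3-oxazolidin-2-one, via mixed pivalic anhydride 15 (not isolated)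
Conditions: PivCl, Et3N, THF, −20 °C; then 14, LiCl, −20 °C → rt
Reagents that add atoms: none
Why: N-acylation through the mixed pivalic anhydride (attack at the less hindered carbonyl) attaches the Evans auxiliary without strong base.

**Step 11**
Reactants: 16 (4R)-4-benzyl-3-[(5R)-5-methylhept-6-enoyl]-1,3-oxazolidin-2-one; 7 (4R,5R)-2,2,5-trimethyl-5-(prop-2-en-1-yl)-1,3-dioxolane-4-carbaldehyde
Product: 18 (4R)-4-benzyl-3-[(2R,5R)-2-{(R)-hydroxy[(4S,5R)-2,2,5-trimethyl-5-(prop-2-en-1-yl)-1,3-dioxolan-4-yl]methyl}-5-methylhept-6-enoyl]-1,3-oxazolidin-2-one, via boron enolate 17 (not isolated)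
Conditions: Bu2BOTf, iPr2NEt, CH2Cl2, −78 → 0 °C; then 7, −78 → 0 °C; pH 7 buffer, MeOH, H2O2
Reagents that add atoms: none
Why: Evans syn-aldol in which the (Z)-dibutylboron enolate reacts through a Zimmerman–Traxler chair on the face away from the (R)-benzyl group, setting the α-carbon (R) and the carbinol carbon (R) syn; this is reagent control against the aldehyde's own Cornforth/Felkin preference (a mismatched pair), so a dr near 5–10:1 is expected and the minor isomers, including any adduct of residual ent-7, are removed by chromatography.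

**Step 12**
Reactants: 18 syn-aldol imide
Product: 19 methyl (2R,5R)-2-{(R)-hydroxy[(4S,5R)-2,2,5-trimethyl-5-(prop-2-en-1-yl)-1,3-dioxolan-4-yl]methyl}-5-methylhept-6-enoate
Conditions: MeMgBr, MeOH, CH2Cl2, 0 °C
Reagents that add atoms: methanol, CO
Why: transesterification with bromomagnesium methoxide cleaves the β-hydroxy imide at the exocyclic carbonyl without retro-aldol or α-epimerisation and releases the auxiliary for recovery.

**Step 13**
Reactants: 19 β-hydroxy methyl ester
Product: 20 (3R,6R)-3-{(R)-hydroxy[(4S,5R)-2,2,5-trimethyl-5-(prop-2-en-1-yl)-1,3-dioxolan-4-yl]methyl}-2,6-dimethyloct-7-en-2-ol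
Conditions: MeMgBr (6 equiv), THF, 0 °C → rt
Reagents that add atoms: methylmagnesium bromide, C[Mg]Br
Why: double Grignard addition to the ester builds the hydroxyisopropyl group, the magnesium alkoxide of the β-hydroxyl being stable to retro-aldol at this temperature, and no stereocentre is created.

**Step 14**
Reactants: 20 acyclic diene diol
Product: 21 (3aS,4R,5R,8R,11aR)-5-(2-hydroxypropan-2-yl)-2,2,8,11a-tetramethyl-3a,4,5,6,7,8,11,11a-octahydrocyclodeca[d][1,3]dioxol-4-ol (E/Z mixture at the 9,10-alkene)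
Conditions: second-generation Grubbs catalyst (10 mol %), 1,4-benzoquinone (20 mol %), CH2Cl2 (1 mM), 40 °C
Reagents that add atoms: none
Why: ring-closing metathesis of the two monosubstituted alkenes at high dilution forms the ten-membered ring, helped by the cis-fused dioxolane that turns the two chains toward each other, and benzoquinone suppresses alkene migration; the E/Z mixture converges in the next step.

**Step 15**
Reactants: 21 cyclodecene acetonide diol
Product: 22 (3aS,4R,5R,8S,11aR)-5-(2-hydroxypropan-2-yl)-2,2,8,11a-tetramethyldecahydrocyclodeca[d][1,3]dioxol-4-ol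
Conditions: TsNHNH2, NaOAc, DME/H2O, 85 °C
Reagents that add atoms: none
Why: diimide reduction saturates the ring alkene by concerted syn hydrogen transfer without any metal hydride, so the allylic C-methyl stereocentre cannot be scrambled by double-bond migration.

**Step 16**
Reactants: 22 saturated acetonide diol; 23 angelic acid ((2Z)-2-methylbut-2-enoic acid)
Product: 25 (3aS,4R,5R,8S,11aR)-5-(2-hydroxypropan-2-yl)-2,2,8,11a-tetramethyldecahydrocyclodeca[d][1,3]dioxol-4-yl (2Z)-2-methylbut-2-enoate, via mixed Yamaguchi anhydride 24 (not isolated)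
Conditions: 23, 2,4,6-trichlorobenzoyl chloride, Et3N, toluene, rt; then 22, toluene, 80 °C
Reagents that add atoms: none
Why: Yamaguchi-type esterification run without DMAP, in which the secondary alcohol attacks the unhindered angeloyl carbonyl of the mixed anhydride under conditions known to keep the Z geometry, while the tertiary hydroxyl is too hindered to compete.

**Step 17**
Reactants: 25 angelate acetonide
Product: 26 (1R,2S,3R,7S,10R)-2,3-dihydroxy-10-(2-hydroxypropan-2-yl)-3,7-dimethylcyclodecyl (2Z)-2-methylbut-2-enoate (target)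
Conditions: AcOH/H2O/THF (3:1:1), 45 °C
Reagents that add atoms: none
Why: mild acid-catalysed acetal hydrolysis frees the secondary/tertiary diol without ester cleavage, acyl migration or dehydration of the tertiary alcohols, giving the target with all five stereocentres as set earlier.

## Compound list

1 | benzyloxyacetaldehyde | O=CCOCc1ccccc1 | starting material
2 | rac-1-(benzyloxy)-3-methylbut-3-en-2-ol | C=C(C)C(O)COCc1ccccc1 | intermediate
3 | (1S)-2-(benzyloxy)-1-[(2R)-2-methyloxiran-2-yl]ethan-1-ol | c1ccccc1COC[C@H](O)[C@@]1(C)CO1 | intermediate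
4 | (2S,3R)-1-(benzyloxy)-3-methylhex-5-ene-2,3-diol | c1ccccc1COC[C@H](O)[C@](C)(O)CC=C | intermediate
5 | (4S,5R)-4-[(benzyloxy)methyl]-2,2,5-trimethyl-5-(prop-2-en-1-yl)-1,3-dioxolane | c1ccccc1COC[C@@H]1OC(C)(C)O[C@]1(C)CC=C | intermediate
6 | [(4S,5R)-2,2,5-trimethyl-5-(prop-2-en-1-yl)-1,3-dioxolan-4-yl]methanol | OC[C@@H]1OC(C)(C)O[C@]1(C)CC=C | intermediate
7 | (4R,5R)-2,2,5-trimethyl-5-(prop-2-en-1-yl)-1,3-dioxolane-4-carbaldehyde | O=C[C@@H]1OC(C)(C)O[C@]1(C)CC=C | intermediate
8 | (3R)-3,7-dimethylocta-1,6-diene ((R)-β-citronellene) | CC(C)=CCC[C@@H](C)C=C | starting material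
9 | 2,2-dimethyl-3-[(3R)-3-methylpent-4-en-1-yl]oxirane (both epimers at the oxirane CH) | CC1(C)OC1CC[C@@H](C)C=C | intermediate
10 | (4R)-4-methylhex-5-enal | O=CCC[C@@H](C)C=C | intermediate
11 | (3R)-7-methoxy-3-methylhepta-1,6-diene (E/Z enol ether) | COC=CCC[C@@H](C)C=C | intermediate
12 | (5R)-5-methylhept-6-enal | O=CCCC[C@@H](C)C=C | intermediate
13 | (5R)-5-methylhept-6-enoic acid | OC(=O)CCC[C@@H](C)C=C | intermediate
14 | (4R)-4-benzyl-1,3-oxazolidin-2-one | O=C1N[C@H](Cc2ccccc2)CO1 | starting material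
15 | 2,2-dimethylpropanoic (5R)-5-methylhept-6-enoic anhydride | CC(C)(C)C(=O)OC(=O)CCC[C@@H](C)C=C | intermediate
16 | (4R)-4-benzyl-3-[(5R)-5-methylhept-6-enoyl]-1,3-oxazolidin-2-one | O=C(CCC[C@@H](C)C=C)N1[C@H](Cc2ccccc2)COC1=O | intermediate
17 | (4R)-4-benzyl-3-[(1Z,5R)-1-[(dibutylboranyl)oxy]-5-methylhepta-1,6-dien-1-yl]-1,3-oxazolidin-2-one (boron enolate of 16) | CCCCB(CCCC)O/C(=C\CC[C@@H](C)C=C)N1[C@H](Cc2ccccc2)COC1=O | intermediate
18 | (4R)-4-benzyl-3-[(2R,5R)-2-{(R)-hydroxy[(4S,5R)-2,2,5-trimethyl-5-(prop-2-en-1-yl)-1,3-dioxolan-4-yl]methyl}-5-methylhept-6-enoyl]-1,3-oxazolidin-2-one | O[C@@H]([C@@H]1OC(C)(C)O[C@]1(C)CC=C)[C@H](C(=O)N2[C@H](Cc3ccccc3)COC2=O)CC[C@@H](C)C=C | intermediate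
19 | methyl (2R,5R)-2-{(R)-hydroxy[(4S,5R)-2,2,5-trimethyl-5-(prop-2-en-1-yl)-1,3-dioxolan-4-yl]methyl}-5-methylhept-6-enoate | O[C@@H]([C@@H]1OC(C)(C)O[C@]1(C)CC=C)[C@H](C(=O)OC)CC[C@@H](C)C=C | intermediate
20 | (3R,6R)-3-{(R)-hydroxy[(4S,5R)-2,2,5-trimethyl-5-(prop-2-en-1-yl)-1,3-dioxolan-4-yl]methyl}-2,6-dimethyloct-7-en-2-ol | O[C@@H]([C@@H]1OC(C)(C)O[C@]1(C)CC=C)[C@H](C(C)(C)O)CC[C@@H](C)C=C | intermediate
21 | (3aS,4R,5R,8R,11aR)-5-(2-hydroxypropan-2-yl)-2,2,8,11a-tetramethyl-3a,4,5,6,7,8,11,11a-octahydrocyclodeca[d][1,3]dioxol-4-ol (E/Z) | O[C@@H]1[C@H](C(C)(C)O)CC[C@@H](C)C=CC[C@@]2(C)OC(C)(C)O[C@@H]12 | intermediate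
22 | (3aS,4R,5R,8S,11aR)-5-(2-hydroxypropan-2-yl)-2,2,8,11a-tetramethyldecahydrocyclodeca[d][1,3]dioxol-4-ol | O[C@@H]1[C@H](C(C)(C)O)CC[C@@H](C)CCC[C@@]2(C)OC(C)(C)O[C@@H]12 | intermediate
23 | angelic acid, (2Z)-2-methylbut-2-enoic acid | C/C=C(/C)C(=O)O | starting material
24 | (2Z)-2-methylbut-2-enoic 2,4,6-trichlorobenzoic anhydride | C/C=C(/C)C(=O)OC(=O)c1c(Cl)cc(Cl)cc1Cl | intermediate
25 | (3aS,4R,5R,8S,11aR)-5-(2-hydroxypropan-2-yl)-2,2,8,11a-tetramethyldecahydrocyclodeca[d][1,3]dioxol-4-yl (2Z)-2-methylbut-2-enoate | C/C=C(/C)C(=O)O[C@@H]1[C@H](C(C)(C)O)CC[C@@H](C)CCC[C@@]2(C)OC(C)(C)O[C@@H]12 | intermediate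
26 | (1R,2S,3R,7S,10R)-2,3-dihydroxy-10-(2-hydroxypropan-2-yl)-3,7-dimethylcyclodecyl (2Z)-2-methylbut-2-enoate | C/C=C(/C)C(=O)O[C@@H]1[C@H](C(C)(C)O)CC[C@@H](C)CCC[C@@](C)(O)[C@H]1O | target

## Step count and risks

Total step count: 17. Longest linear sequence: 13 steps (steps 1–6, then 11–17); the imide branch is 4 steps (7–10).

**Most likely to fail, 1: step 14 (ring-closing metathesis to a ten-membered carbocycle).** The risk is oligomerisation instead of ring closure. The fallback sets out from 20 and comes back at 21. Both hydroxyls of 20 are silylated (TESOTf, 2,6-lutidine, CH2Cl2) to give the bis(triethylsilyl) ether of 20 F1. Both terminal alkenes are ozonised (O3, CH2Cl2, −78 °C; PPh3) to give the dialdehyde F2. An intramolecular McMurry coupling (TiCl3(DME)1.5, Zn–Cu, DME, reflux, syringe-pump addition) then closes the ring at the same two carbons to give the bis(triethylsilyl) ether of 21 F3. Bu4NF in THF returns 21. The α-methyl aldehyde of F2 must be handled cold and used at once to keep its configuration.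

**Most likely to fail, 2: step 11 (mismatched Evans aldol).** The risk is poor diastereoselectivity or a sluggish reaction with the hindered aldehyde. The fallback sets out from 15 (made from 13 as in step 10) and from 7, and comes back at 19; the C–C bond is made by a crossed Claisen-type C-acylation instead.
- Anhydride 15 is coupled with purchased (4S)-4-benzyl-1,3-oxazolidin-2-one (LiCl, Et3N) to give (4S)-4-benzyl-3-[(5R)-5-methylhept-6-enoyl]-1,3-oxazolidin-2-one F4.
- LiN(iPr)2 (THF, −78 °C) converts it into its lithium (Z)-enolate F5.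
- Aldehyde 7 is oxidised (NaClO2, NaH2PO4, 2-methylbut-2-ene) to (4R,5R)-2,2,5-trimethyl-5-(prop-2-en-1-yl)-1,3-dioxolane-4-carboxylic acid F6.
- F6 is converted with 1-chloro-N,N,2-trimethylprop-1-en-1-amine into the acid chloride F7.
- F5 and F7 give the β-keto imide F8; the acyl group enters the chelated enolate anti to the benzyl group, which with the (S)-auxiliary gives the required R configuration at the α-carbon.
- Zn(BH4)2 (CH2Cl2/Et2O, −20 °C) reduces the ketone through the six-membered 1,3-dicarbonyl zinc chelate, anti to the α-substituent, to the syn-aldol imide with the (S)-auxiliary F9. The Felkin preference of the dioxolane stereocentre points the same way; a competing chelate to the dioxolane oxygen would oppose it and is the residual risk.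
- MeMgBr/MeOH as in step 12 then gives 19.

**Most likely to fail, 3: step 16 (angeloylation of a hindered alcohol).** The risk is low conversion or Z → E isomerisation to the tiglate. The fallback sets out from 22 and comes back at 25; the Z-alkene is built on the ester instead of being carried in. Alcohol 22 is esterified with 2-[bis(2,2,2-trifluoroethoxy)phosphoryl]propanoic acid (DCC, DMAP, CH2Cl2; no alkene geometry is at stake, so DMAP can be used) to give the phosphonopropanoate ester of 22 F10. KN(SiMe3)2 with 18-crown-6 (THF, −78 °C) gives its potassium phosphonate carbanion F11. Acetaldehyde then gives the (Z)-trisubstituted enoate 25 by Still–Gennari olefination.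

## Further compounds

F1 | step 14 | bis(triethylsilyl) ether of 20 (both hydroxyls as OSiEt3) | CC[Si](CC)(CC)O[C@@H]([C@@H]1OC(C)(C)O[C@]1(C)CC=C)[C@H](C(C)(C)O[Si](CC)(CC)CC)CC[C@@H](C)C=C
F2 | step 14 | dialdehyde from F1 (allyl group cut to CH2CHO, vinyl group cut to CHO) | CC[Si](CC)(CC)O[C@@H]([C@@H]1OC(C)(C)O[C@]1(C)CC=O)[C@H](C(C)(C)O[Si](CC)(CC)CC)CC[C@@H](C)C=O
F3 | step 14 | bis(triethylsilyl) ether of 21 (E/Z) | CC[Si](CC)(CC)O[C@@H]1[C@H](C(C)(C)O[Si](CC)(CC)CC)CC[C@@H](C)C=CC[C@@]2(C)OC(C)(C)O[C@@H]12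
F4 | step 11 | (4S)-4-benzyl-3-[(5R)-5-methylhept-6-enoyl]-1,3-oxazolidin-2-one | O=C(CCC[C@@H](C)C=C)N1[C@@H](Cc2ccccc2)COC1=O
F5 | step 11 | lithium (Z)-enolate of F4 | [Li]O/C(=C\CC[C@@H](C)C=C)N1[C@@H](Cc2ccccc2)COC1=O
F6 | step 11 | (4R,5R)-2,2,5-trimethyl-5-(prop-2-en-1-yl)-1,3-dioxolane-4-carboxylic acid | OC(=O)[C@@H]1OC(C)(C)O[C@]1(C)CC=C
F7 | step 11 | (4R,5R)-2,2,5-trimethyl-5-(prop-2-en-1-yl)-1,3-dioxolane-4-carbonyl chloride | ClC(=O)[C@@H]1OC(C)(C)O[C@]1(C)CC=C
F8 | step 11 | (4S)-4-benzyl-3-[(2R,5R)-5-methyl-2-{[(4R,5R)-2,2,5-trimethyl-5-(prop-2-en-1-yl)-1,3-dioxolan-4-yl]carbonyl}hept-6-enoyl]-1,3-oxazolidin-2-one | O=C([C@@H]1OC(C)(C)O[C@]1(C)CC=C)[C@H](C(=O)N2[C@@H](Cc3ccccc3)COC2=O)CC[C@@H](C)C=C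
F9 | step 11 | (4S)-4-benzyl-3-[(2R,5R)-2-{(R)-hydroxy[(4S,5R)-2,2,5-trimethyl-5-(prop-2-en-1-yl)-1,3-dioxolan-4-yl]methyl}-5-methylhept-6-enoyl]-1,3-oxazolidin-2-one | O[C@@H]([C@@H]1OC(C)(C)O[C@]1(C)CC=C)[C@H](C(=O)N2[C@@H](Cc3ccccc3)COC2=O)CC[C@@H](C)C=C
F10 | step 16 | 2-[bis(2,2,2-trifluoroethoxy)phosphoryl]propanoate ester of 22 (both epimers at the phosphorus-bearing carbon) | CC(C(=O)O[C@@H]1[C@H](C(C)(C)O)CC[C@@H](C)CCC[C@@]2(C)OC(C)(C)O[C@@H]12)P(=O)(OCC(F)(F)F)OCC(F)(F)F
F11 | step 16 | potassium phosphonate carbanion of F10 | [K+].C[C-](C(=O)O[C@@H]1[C@H](C(C)(C)O)CC[C@@H](C)CCC[C@@]2(C)OC(C)(C)O[C@@H]12)P(=O)(OCC(F)(F)F)OCC(F)(F)F
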